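**Retrosynthetic overview**
1. Feature: in ring B (the benzene ring fused to the δ-lactone), C8a bears the lactone carbonyl and its neighbour C4a bears the benzylic CH2, and the oxygens on C6 and C8 are meta to each other. C8a/C4a are read as the two carbons of a 2-alkynoate and C5–C8 as four carbons of cyclohexane-1,3-dione, whose remaining CH2CH2 leaves as ethylene.
2. Endgame: the ring A ketone comes from its dioxolane. The seven-membered depsidone ring is opened at the C5–O aryl ether (intramolecular Ullmann from a C5 bromide) and then at the C6–O ester (depside coupling).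
3. The tetrahydropyran and δ-lactone rings come from one open keto alcohol ester. Acid closes both, and the (R)-carbinol carbon from (R)-butane-1,3-diol sets the spiro carbon under thermodynamic control.
4. Ring B comes from 1,3-bis(trimethylsilyloxy)cyclohexa-1,3-diene and an ynoate carrying the masked chiral chain (Alder–Rickert). Ring A has the same 2-O/4-O/6-CH2 benzoate pattern and comes from the same diene and an achiral ynoate.
5. Order of ring formation: ring B; tetrahydropyran and δ-lactone in one operation; ring A in a side branch; the seven-membered ring last.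

Key step: step 10

Remark: ring B locants follow isochroman-1-one numbering (C1 lactone carbonyl, C3 spiro carbon, C4 benzylic CH2, C5 and C7 arene CH, C6 and C8 oxygenated carbons); primed locants belong to the tetrahydropyran. The cycloaddition sets four of the five ring B substituents. The ether oxygen on C5 is brought in afterwards through a bromide, because a direct dehydrogenative phenol coupling could not tell C5 from C7.

**Route**

Step 1
Reactants: 1 (R)-butane-1,3-diol
Product: 2 (2R)-4-iodobutan-2-ol
Conditions: I2 (1.0 equiv), PPh3, imidazole, CH2Cl2, 0 °C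
Reagents that add atoms: iodine, II
Why: Appel-type iodination takes the unhindered primary hydroxyl much faster than the secondary one and does not touch the carbinol stereocentre.

Step 2
Reactants: 2 (2R)-4-iodobutan-2-ol
Product: 3 tert-butyl{[(2R)-4-iodobutan-2-yl]oxy}dimethylsilane
Conditions: TBSCl, imidazole, DMF, rt
Reagents that add atoms: tert-butyldimethylsilyl chloride (TBSCl), CC(C)(C)[Si](C)(C)Cl
Why: Imidazole-promoted silylation gives a secondary silyl ether that should survive the strong bases, the hydride and the heating to come, and that is removed in the acid step.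

Step 3
Reactants: 3 tert-butyl{[(2R)-4-iodobutan-2-yl]oxy}dimethylsilane; 4 ethyl acetoacetate
Product: 6 ethyl (7R)-7-(tert-butyldimethylsilyloxy)-3-oxooctanoate, via acetoacetate dianion 5 (not isolated)
Conditions: 4, NaH, THF, 0 °C; n-BuLi, 0 °C; then 3, 0 °C → rt; aq. NH4Cl
Reagents that add atoms: none
Why: In the Huckin–Weiler γ-alkylation the dianion reacts only at its more basic terminal carbon, here by SN2 on a primary iodide far from the stereocentre.

Step 4
Reactants: 6 ethyl (7R)-7-(tert-butyldimethylsilyloxy)-3-oxooctanoate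
Product: 7 ethyl 2-{2-[(4R)-4-(tert-butyldimethylsilyloxy)pentyl]-1,3-dioxolan-2-yl}acetate
Conditions: TMSOCH2CH2OTMS, TMSOTf (5 mol %), CH2Cl2, −78 → −20 °C; pyridine quench
Reagents that add atoms: 1,2-bis(trimethylsilyloxy)ethane, C[Si](C)(C)OCCO[Si](C)(C)C
Why: Noyori ketalisation is aprotic, runs cold and is driven by formation of hexamethyldisiloxane, so it should spare the TBS ether that hot sulfonic acid and glycol would endanger.

Step 5
Reactants: 7 ethyl 2-{2-[(4R)-4-(tert-butyldimethylsilyloxy)pentyl]-1,3-dioxolan-2-yl}acetate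
Product: 8 2-{2-[(4R)-4-(tert-butyldimethylsilyloxy)pentyl]-1,3-dioxolan-2-yl}acetaldehyde
Conditions: i-Bu2AlH (1.05 equiv), CH2Cl2, −78 °C; aq. potassium sodium tartrate
Reagents that add atoms: none
Why: Partial ester reduction stops at the aluminium hemiacetal at −78 °C, and chelation by the neighbouring dioxolane oxygens helps to hold it there.

Step 6
Reactants: 8 2-{2-[(4R)-4-(tert-butyldimethylsilyloxy)pentyl]-1,3-dioxolan-2-yl}acetaldehyde
Product: 9 2-[(4R)-4-(tert-butyldimethylsilyloxy)pentyl]-2-(prop-2-yn-1-yl)-1,3-dioxolane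
Conditions: MeC(O)C(N2)P(O)(OMe)2, K2CO3, MeOH, 0 °C → rt
Reagents that add atoms: dimethyl (1-diazo-2-oxopropyl)phosphonate, COP(=O)(OC)C(=[N+]=[N-])C(C)=O
Why: Seyferth–Gilbert homologation in its Ohira–Bestmann form turns the aldehyde into the terminal alkyne with only carbonate as base, which keeps β-elimination of the ketal in check.

Step 7
Reactants: 9 2-[(4R)-4-(tert-butyldimethylsilyloxy)pentyl]-2-(prop-2-yn-1-yl)-1,3-dioxolane
Product: 11 methyl 4-{2-[(4R)-4-(tert-butyldimethylsilyloxy)pentyl]-1,3-dioxolan-2-yl}but-2-ynoate, via lithium acetylide 10 (not isolated)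
Conditions: n-BuLi, THF, −78 °C; then cannulated into ClCO2Me (excess), −78 °C
Reagents that add atoms: methyl chloroformate, COC(=O)Cl
Why: This is C-acylation of a lithium acetylide with a chloroformate, and inverse addition keeps base away from the acidic propargylic CH2 of the product so that the allenoate should not form.

Step 8
Reactants: 12 cyclohexane-1,3-dione
Product: 13 3-(trimethylsilyloxy)cyclohex-2-en-1-one
Conditions: TMSCl, Et3N, Et2O, 0 °C → rt; filtration, distillation
Reagents that add atoms: chlorotrimethylsilane, C[Si](C)(C)Cl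
Why: O-silylation of the strongly enolised 1,3-diketone gives the vinylogous silyl ester.

Step 9
Reactants: 13 3-(trimethylsilyloxy)cyclohex-2-en-1-one
Product: 15 1,3-bis(trimethylsilyloxy)cyclohexa-1,3-diene, via lithium dienolate 14 (not isolated)
Conditions: lithium diisopropylamide, THF, −78 °C; then TMSCl, −78 °C → rt; non-aqueous work-up, distillation
Reagents that add atoms: chlorotrimethylsilane, C[Si](C)(C)Cl
Why: Kinetic α′-deprotonation of the vinylogous ester gives the cross-conjugated dienolate, and its O-silylation gives the 1,3-dioxygenated ring diene with one unsubstituted terminus.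

Step 10
Reactants: 11 methyl 4-{2-[(4R)-4-(tert-butyldimethylsilyloxy)pentyl]-1,3-dioxolan-2-yl}but-2-ynoate; 15 1,3-bis(trimethylsilyloxy)cyclohexa-1,3-diene
Product: 17 methyl 2,4-bis(trimethylsilyloxy)-6-({2-[(4R)-4-(tert-butyldimethylsilyloxy)pentyl]-1,3-dioxolan-2-yl}methyl)benzoate, via bicyclo[2.2.2]octadiene adduct 16 (not isolated)
Conditions: 15 (2.5 equiv), neat, base-washed sealed tube, argon, 150–160 °C; excess 15 removed in vacuo
Reagents that add atoms: none
Why: A thermal normal-demand [4+2] cycloaddition of the doubly donor-substituted diene 15 to the acceptor alkyne 11 gives adduct 16, which at the same temperature loses its CH2CH2 bridge as ethylene by retro-[4+2], so aromatisation makes the sequence irreversible. This is the Alder–Rickert reaction, known for 1,3-bis(silyloxy)cyclohexa-1,3-dienes and 2-alkynoates as a route to 6-substituted 2,4-dihydroxybenzoates. Ring B closes intermolecularly by forming two C–C bonds in one cycloaddition: diene C4 to ynoate Cβ (the later C5–C4a bond) and diene C1 to ynoate Cα (the later C8–C8a bond). No lasting stereocentre is made, because the two bridgehead centres of 16 form without control and vanish with the ethylene, and the (R)-carbinol carbon lies far from every reacting atom. The step needs one regiochemistry, the ester next to a silyloxy carbon; both oxygens of 15 push electron density onto its unsubstituted terminus, which pairs with the electrophilic β-carbon of 11, and this pairing also places the bulky ketal chain next to H and not next to the bridgehead OSiMe3. Neutral, acid-free conditions should leave the dioxolane, the TBS ether and the propargylic CH2 intact.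

Step 11
Reactants: 17 methyl 2,4-bis(trimethylsilyloxy)-6-({2-[(4R)-4-(tert-butyldimethylsilyloxy)pentyl]-1,3-dioxolan-2-yl}methyl)benzoate
Product: 19 (3S,6'R)-6,8-dihydroxy-6'-methyl-3',4',5',6'-tetrahydrospiro[isochromane-3,2'-pyran]-1-one, via keto alcohol ester 18 (not isolated)
Conditions: 3 M aq. HCl, THF, 40 °C; solvent switch; then TsOH·H2O (0.1 equiv), toluene, 4 Å MS, 80 °C
Reagents that add atoms: water, O
Why: Acid hydrolysis of the silyl ethers and the dioxolane is followed by spiroketalisation and lactonisation (the C6' hydroxyl adds to the ketone and the hemiketal hydroxyl displaces methanol from the neighbouring ester), and since the acyloxy ketal ionises reversibly under acid, C3 settles thermodynamically as 3S, the isomer whose tetrahydropyran chair, fixed by the equatorial (6'R)-methyl group, holds the lactone oxygen axial (anomeric effect) and the benzylic CH2 equatorial.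

Step 12
Reactants: 19 (3S,6'R)-6,8-dihydroxy-6'-methyl-3',4',5',6'-tetrahydrospiro[isochromane-3,2'-pyran]-1-one
Product: 20 (3S,6'R)-5-bromo-6,8-dihydroxy-6'-methyl-3',4',5',6'-tetrahydrospiro[isochromane-3,2'-pyran]-1-one
Conditions: NBS (1.0 equiv), MeCN, −20 → 0 °C, dark
Reagents that add atoms: N-bromosuccinimide, O=C1CCC(=O)N1Br
Why: In this electrophilic aromatic bromination C5 is para to the chelated C8 hydroxyl and ortho to the C6 hydroxyl, the site at which 6-alkyl-2,4-dihydroxybenzoates take up halogen in preference to the carbon between the two oxygens, and one equivalent in the cold limits dibromination.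

Step 13
Reactants: 21 ethyl 3-oxooctanoate
Product: 22 ethyl 2-(2-pentyl-1,3-dioxolan-2-yl)acetate
Conditions: HOCH2CH2OH, TsOH·H2O (cat.), toluene, reflux, Dean–Stark
Reagents that add atoms: ethylene glycol, OCCO
Why: This is a standard azeotropic ketalisation of a β-keto ester that has no acid-sensitive group.

Step 14
Reactants: 22 ethyl 2-(2-pentyl-1,3-dioxolan-2-yl)acetate
Product: 23 2-(2-pentyl-1,3-dioxolan-2-yl)acetaldehyde
Conditions: i-Bu2AlH (1.05 equiv), CH2Cl2, −78 °C; aq. potassium sodium tartrate
Reagents that add atoms: none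
Why: This is the same partial ester reduction as in step 5, arrested at the chelated aluminium hemiacetal.

Step 15
Reactants: 23 2-(2-pentyl-1,3-dioxolan-2-yl)acetaldehyde
Product: 24 2-pentyl-2-(prop-2-yn-1-yl)-1,3-dioxolane
Conditions: MeC(O)C(N2)P(O)(OMe)2, K2CO3, MeOH, 0 °C → rt
Reagents that add atoms: dimethyl (1-diazo-2-oxopropyl)phosphonate, COP(=O)(OC)C(=[N+]=[N-])C(C)=O
Why: This is the same Ohira–Bestmann form of the Seyferth–Gilbert homologation as in step 6.

Step 16
Reactants: 24 2-pentyl-2-(prop-2-yn-1-yl)-1,3-dioxolane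
Product: 26 benzyl 4-(2-pentyl-1,3-dioxolan-2-yl)but-2-ynoate, via lithium acetylide 25 (not isolated)
Conditions: n-BuLi, THF, −78 °C; then cannulated into ClCO2Bn (excess), −78 °C
Reagents that add atoms: benzyl chloroformate, O=C(Cl)OCc1ccccc1
Why: This is acylation of the lithium acetylide as in step 7, with a benzyl ester chosen so that the hindered ring A acid can later be freed by hydrogenolysis instead of hot saponification.

Step 17
Reactants: 26 benzyl 4-(2-pentyl-1,3-dioxolan-2-yl)but-2-ynoate; 15 1,3-bis(trimethylsilyloxy)cyclohexa-1,3-diene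
Product: 29 benzyl 2,4-dihydroxy-6-[(2-pentyl-1,3-dioxolan-2-yl)methyl]benzoate, via bicyclo[2.2.2]octadiene adduct 27 (not isolated), via bis(trimethylsilyl) ether 28 (not isolated)
Conditions: 15 (2.5 equiv), neat, base-washed sealed tube, argon, 150–160 °C; then K2CO3 (cat.), MeOH, 0 °C
Reagents that add atoms: none
Why: This second Alder–Rickert reaction uses the same polarity match (unsubstituted diene terminus to ynoate β-carbon), and brief catalytic methanolysis then strips only the labile aryl trimethylsilyl ethers, leaving the dioxolane and the doubly ortho-substituted benzyl ester alone.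

Step 18
Reactants: 29 benzyl 2,4-dihydroxy-6-[(2-pentyl-1,3-dioxolan-2-yl)methyl]benzoate
Product: 30 benzyl 2-hydroxy-4-methoxy-6-[(2-pentyl-1,3-dioxolan-2-yl)methyl]benzoate
Conditions: MeI (1.1 equiv), K2CO3 (1.1 equiv), acetone, rt
Reagents that add atoms: iodomethane, CI
Why: In this Williamson O-methylation the 4-hydroxyl is the more acidic and the free one, while the 2-hydroxyl is held in a hydrogen bond to the ester carbonyl and stays unalkylated.

Step 19
Reactants: 30 benzyl 2-hydroxy-4-methoxy-6-[(2-pentyl-1,3-dioxolan-2-yl)methyl]benzoate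
Product: 31 2-hydroxy-4-methoxy-6-[(2-pentyl-1,3-dioxolan-2-yl)methyl]benzoic acid
Conditions: H2 (1 atm), Pd/C (10 wt %), EtOAc, rt; filtered, concentrated cold, used at once
Reagents that add atoms: none
Why: Benzyl ester hydrogenolysis frees the acid under neutral conditions, and immediate use avoids both decarboxylation and opening of the neighbouring dioxolane by the carboxyl group.

Step 20
Reactants: 31 2-hydroxy-4-methoxy-6-[(2-pentyl-1,3-dioxolan-2-yl)methyl]benzoic acid; 20 (3S,6'R)-5-bromo-6,8-dihydroxy-6'-methyl-3',4',5',6'-tetrahydrospiro[isochromane-3,2'-pyran]-1-one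
Product: 32 bromodepside: the C6–O ester of 20 with acid 31 (C5–Br, C8–OH and ring A 2-OH free, ring A ketone as dioxolane, 3S,6'R)
Conditions: DCC (1.1 equiv), DMAP (0.1 equiv), CH2Cl2, 0 °C → rt
Reagents that add atoms: none
Why: In this Steglich esterification (depside coupling) the C8 hydroxyl of 20 and the 2-hydroxyl of 31 are both tied up in hydrogen bonds to their ortho carbonyl groups, so only the C6 hydroxyl should be acylated, and the neutral medium spares both ketals.

Step 21
Reactants: 32 bromodepside
Product: 33 depsidone ketal: the target skeleton with the ring A side chain as (2-pentyl-1,3-dioxolan-2-yl)methyl (3S,6'R)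
Conditions: CuI (20 mol %), N,N-dimethylglycine (40 mol %), Cs2CO3 (3 equiv), 1,4-dioxane (0.01 M), 90 °C; NaH2PO4 buffer work-up
Reagents that add atoms: none
Why: In this intramolecular Ullmann diaryl ether synthesis the monovalent copper phenoxide of the ring A 2-hydroxyl is held by the ester tether next to the C5–Br bond and closes the seven-membered ring, and because only C5 carries a halogen the ether cannot form at C7.

Step 22
Reactants: 33 depsidone ketal
Product: 34 target CNP0301127.1
Conditions: 0.5 M HCl in THF–H2O (4:1), rt, stopped as soon as 33 is consumed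
Reagents that add atoms: water, O
Why: Mild acid hydrolysis removes the dialkyl ketone dioxolane, while the spiro acyloxy ketal is already the form favoured under acid and keeps 3S, and short exposure limits attack of the ring A enol on the depsidone carbonyl.

**Compound list**
1 | (R)-butane-1,3-diol | C[C@@H](O)CCO | starting material
2 | (2R)-4-iodobutan-2-ol | ICC[C@@H](C)O | intermediate
3 | tert-butyl{[(2R)-4-iodobutan-2-yl]oxy}dimethylsilane | ICC[C@@H](C)O[Si](C)(C)C(C)(C)C | intermediate
4 | ethyl acetoacetate | CCOC(=O)CC(C)=O | starting material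
5 | sodium lithium dianion of ethyl acetoacetate | C=C([O-])C=C([O-])OCC.[Li+].[Na+] | intermediate
6 | ethyl (7R)-7-(tert-butyldimethylsilyloxy)-3-oxooctanoate | CCOC(=O)CC(=O)CCC[C@@H](C)O[Si](C)(C)C(C)(C)C | intermediate
7 | ethyl 2-{2-[(4R)-4-(tert-butyldimethylsilyloxy)pentyl]-1,3-dioxolan-2-yl}acetate | CCOC(=O)CC1(OCCO1)CCC[C@@H](C)O[Si](C)(C)C(C)(C)C | intermediate
8 | 2-{2-[(4R)-4-(tert-butyldimethylsilyloxy)pentyl]-1,3-dioxolan-2-yl}acetaldehyde | O=CCC1(OCCO1)CCC[C@@H](C)O[Si](C)(C)C(C)(C)C | intermediate
9 | 2-[(4R)-4-(tert-butyldimethylsilyloxy)pentyl]-2-(prop-2-yn-1-yl)-1,3-dioxolane | C#CCC1(OCCO1)CCC[C@@H](C)O[Si](C)(C)C(C)(C)C | intermediate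
10 | lithium acetylide of 9 | [Li]C#CCC1(OCCO1)CCC[C@@H](C)O[Si](C)(C)C(C)(C)C | intermediate
11 | methyl 4-{2-[(4R)-4-(tert-butyldimethylsilyloxy)pentyl]-1,3-dioxolan-2-yl}but-2-ynoate | COC(=O)C#CCC1(OCCO1)CCC[C@@H](C)O[Si](C)(C)C(C)(C)C | intermediate
12 | cyclohexane-1,3-dione | O=C1CCCC(=O)C1 | starting material
13 | 3-(trimethylsilyloxy)cyclohex-2-en-1-one | C[Si](C)(C)OC1=CC(=O)CCC1 | intermediate
14 | lithium cross-conjugated dienolate of 13 | [Li]OC1=CCCC(O[Si](C)(C)C)=C1 | intermediate
15 | 1,3-bis(trimethylsilyloxy)cyclohexa-1,3-diene | C[Si](C)(C)OC1=CC(O[Si](C)(C)C)=CCC1 | intermediate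
16 | methyl 1,5-bis(trimethylsilyloxy)-3-({2-[(4R)-4-(tert-butyldimethylsilyloxy)pentyl]-1,3-dioxolan-2-yl}methyl)bicyclo[2.2.2]octa-2,5-diene-2-carboxylate (bridgeheads not controlled) | COC(=O)C1=C(CC2(OCCO2)CCC[C@@H](C)O[Si](C)(C)C(C)(C)C)C3CCC1(O[Si](C)(C)C)C=C3O[Si](C)(C)C | intermediate
17 | methyl 2,4-bis(trimethylsilyloxy)-6-({2-[(4R)-4-(tert-butyldimethylsilyloxy)pentyl]-1,3-dioxolan-2-yl}methyl)benzoate | COC(=O)c1c(O[Si](C)(C)C)cc(O[Si](C)(C)C)cc1CC1(OCCO1)CCC[C@@H](C)O[Si](C)(C)C(C)(C)C | intermediate
18 | methyl 2,4-dihydroxy-6-[(6R)-6-hydroxy-2-oxoheptyl]benzoate (in equilibrium with its cyclic hemiketal) | COC(=O)c1c(O)cc(O)cc1CC(=O)CCC[C@@H](C)O | intermediate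
19 | (3S,6'R)-6,8-dihydroxy-6'-methyl-3',4',5',6'-tetrahydrospiro[isochromane-3,2'-pyran]-1-one | Oc1cc(O)c3c(c1)C[C@]1(CCC[C@@H](C)O1)OC3=O | intermediate
20 | (3S,6'R)-5-bromo-6,8-dihydroxy-6'-methyl-3',4',5',6'-tetrahydrospiro[isochromane-3,2'-pyran]-1-one | Oc1cc(O)c3c(c1Br)C[C@]1(CCC[C@@H](C)O1)OC3=O | intermediate
21 | ethyl 3-oxooctanoate | CCCCCC(=O)CC(=O)OCC | starting material
22 | ethyl 2-(2-pentyl-1,3-dioxolan-2-yl)acetate | CCCCCC1(CC(=O)OCC)OCCO1 | intermediate
23 | 2-(2-pentyl-1,3-dioxolan-2-yl)acetaldehyde | CCCCCC1(CC=O)OCCO1 | intermediate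
24 | 2-pentyl-2-(prop-2-yn-1-yl)-1,3-dioxolane | CCCCCC1(CC#C)OCCO1 | intermediate
25 | lithium acetylide of 24 | CCCCCC1(CC#C[Li])OCCO1 | intermediate
26 | benzyl 4-(2-pentyl-1,3-dioxolan-2-yl)but-2-ynoate | CCCCCC1(CC#CC(=O)OCc2ccccc2)OCCO1 | intermediate
27 | benzyl 1,5-bis(trimethylsilyloxy)-3-[(2-pentyl-1,3-dioxolan-2-yl)methyl]bicyclo[2.2.2]octa-2,5-diene-2-carboxylate (racemic) | CCCCCC1(OCCO1)CC1=C(C(=O)OCc2ccccc2)C2(O[Si](C)(C)C)CCC1C(O[Si](C)(C)C)=C2 | intermediate
28 | benzyl 2,4-bis(trimethylsilyloxy)-6-[(2-pentyl-1,3-dioxolan-2-yl)methyl]benzoate | CCCCCC1(OCCO1)Cc1cc(O[Si](C)(C)C)cc(O[Si](C)(C)C)c1C(=O)OCc1ccccc1 | intermediate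
29 | benzyl 2,4-dihydroxy-6-[(2-pentyl-1,3-dioxolan-2-yl)methyl]benzoate | CCCCCC1(OCCO1)Cc1cc(O)cc(O)c1C(=O)OCc1ccccc1 | intermediate
30 | benzyl 2-hydroxy-4-methoxy-6-[(2-pentyl-1,3-dioxolan-2-yl)methyl]benzoate | CCCCCC1(OCCO1)Cc1cc(OC)cc(O)c1C(=O)OCc1ccccc1 | intermediate
31 | 2-hydroxy-4-methoxy-6-[(2-pentyl-1,3-dioxolan-2-yl)methyl]benzoic acid | CCCCCC1(OCCO1)Cc1cc(OC)cc(O)c1C(=O)O | intermediate
32 | bromodepside: (3S,6'R)-5-bromo-8-hydroxy-6'-methyl-1-oxo-3',4',5',6'-tetrahydrospiro[isochromane-3,2'-pyran]-6-yl 2-hydroxy-4-methoxy-6-[(2-pentyl-1,3-dioxolan-2-yl)methyl]benzoate | CCCCCC1(OCCO1)Cc1cc(OC)cc(O)c1C(=O)Oc1cc(O)c3c(c1Br)C[C@]1(CCC[C@@H](C)O1)OC3=O | intermediate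
33 | depsidone ketal (target with the ring A ketone as its 1,3-dioxolane) | CCCCCC1(OCCO1)Cc1cc(OC)cc2c1C(=O)Oc1cc(O)c3c(c1O2)C[C@]1(CCC[C@@H](C)O1)OC3=O | intermediate
34 | CNP0301127.1 (spiro carbon S, methyl-bearing carbon R) | CCCCCC(=O)Cc1cc(OC)cc2c1C(=O)Oc1cc(O)c3c(c1O2)C[C@]1(CCC[C@@H](C)O1)OC3=O | target

**Totals**
Total step count: 22. Longest linear sequence: 13 steps (steps 1–7, 10–12, 20–22).

**Steps most likely to fail**

1. Step 21 (ring closure of the depsidone).
   - Risk: the carbonate base may cleave the activated aryl ester. It may also move ring B from the carboxyl oxygen to the ring A phenoxide (a Smiles-type aryl migration at C6). Either could happen before copper inserts into the hindered, electron-rich C5–Br bond.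
   - Fallback: it sets out from 32. Miyaura borylation (PdCl2(dppf), B2pin2, KOAc, 1,4-dioxane, 80 °C) would convert C5–Br into the pinacol boronate depside F1. Oxidative Chan–Lam coupling of its ring A phenol with the C5–B bond (Cu(OAc)2, pyridine, 4 Å MS, CH2Cl2, air, rt) would then close the seven-membered ring without carbonate or heat. It comes back to the route at 33.

2. Step 10 (key cycloaddition).
   - Risk: the β-branched ynoate may add too slowly. At the temperature needed, prototropic shift to the allenoate, loss of glycol from the ketal, decay of the diene or leakage of regiochemistry could then compete.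
   - Fallback: it sets out from iodide 3. Alkylation of the lithium enolate of N-methoxy-N-methylacetamide with 3 (lithium diisopropylamide, THF–DMPU, −78 → 0 °C) would give the Weinreb amide F2. Purchased methyl 2,4-dihydroxy-6-methylbenzoate is protected (MOMCl, i-Pr2NEt, CH2Cl2) as the bis-MOM toluate F3. Lateral lithiation of F3 (lithium diisopropylamide, THF, −78 °C) and acylation with F2 would give the aryl ketone F4. Under the conditions of step 11, F4 loses its MOM and TBS groups and closes the spirolactone, and it comes back to the route at 19.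

3. Step 12 (bromination).
   - Risk: poor site selectivity between C5 and C7, or over-bromination of the doubly activated ring.
   - Fallback: it sets out from 19. Selective acetylation of the non-chelated C6 hydroxyl (Ac2O, pyridine, 0 °C) would give the monoacetate F5. Its only strong donor is then the C8 hydroxyl, so bromination (NBS, MeCN, 0 °C) should go para to it, as in salicylates, to give the bromo acetate F6. Methanolysis of this activated aryl acetate (K2CO3 cat., MeOH, 0 °C) comes back to the route at 20.

**Further compounds**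
F1 | step 21 | pinacol boronate depside (32 with C5–Br replaced by C5–Bpin) | CCCCCC1(OCCO1)Cc1cc(OC)cc(O)c1C(=O)Oc1cc(O)c3c(c1B4OC(C)(C)C(C)(C)O4)C[C@]1(CCC[C@@H](C)O1)OC3=O
F2 | step 10 | (5R)-5-(tert-butyldimethylsilyloxy)-N-methoxy-N-methylhexanamide | CON(C)C(=O)CCC[C@@H](C)O[Si](C)(C)C(C)(C)C
F3 | step 10 | methyl 2,4-bis(methoxymethoxy)-6-methylbenzoate | COCOc1cc(C)c(C(=O)OC)c(OCOC)c1
F4 | step 10 | methyl 2,4-bis(methoxymethoxy)-6-[(6R)-6-(tert-butyldimethylsilyloxy)-2-oxoheptyl]benzoate | COCOc1cc(CC(=O)CCC[C@@H](C)O[Si](C)(C)C(C)(C)C)c(C(=O)OC)c(OCOC)c1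
F5 | step 12 | (3S,6'R)-8-hydroxy-6'-methyl-1-oxo-3',4',5',6'-tetrahydrospiro[isochromane-3,2'-pyran]-6-yl acetate | CC(=O)Oc1cc(O)c3c(c1)C[C@]1(CCC[C@@H](C)O1)OC3=O
F6 | step 12 | (3S,6'R)-5-bromo-8-hydroxy-6'-methyl-1-oxo-3',4',5',6'-tetrahydrospiro[isochromane-3,2'-pyran]-6-yl acetate | CC(=O)Oc1cc(O)c3c(c1Br)C[C@]1(CCC[C@@H](C)O1)OC3=O
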